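The readings are calculated from invented constants, noise included.

One ratio is what I watch here: the time allowed over the half-life of Sub.

| setting | ash | alder | flask |
|---|---|---|---|
| Sub | 0.052 M | 0.12 M | 0.078 M |
| remark | run made earlier | run made earlier |  |
| time |  |  | 15 d |

| run | time / d | Sub / % | Oth / % |
|---|---|---|---|
| ash | 1.04 | 6.8 | 85.1 |
| ash | 3.00 | 0.5 | 95.4 |
| ash | 5.00 | 0 | 95.8 |
| ash | 8.00 | 0.3 | 94.6 |
| ash | 10.0 | 0 | 95.9 |
| ash | 15.0 | 0 | 95.4 |
| ash | 20.0 | 0.4 | 95.6 |
| alder | 1.04 | 6.0 | 84.8 |
| alder | 3.00 | 0.3 | 95.3 |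
| alder | 5.00 | 0 | 95.1 |
| alder | 8.00 | 0 | 96.7 |
| alder | 10.0 | 0 | 95.8 |
| alder | 15.0 | 0 | 95.1 |
| alder | 20.0 | 0.7 | 95.8 |

(readings scatter by 0.5 percentage points)

- which holds at 15 d: what has brought the reaction to rest, or that it has not come to rest (forward and back rates have come level / all of Sub has reacted / it is still moving)
- share of the Sub used up at 15 d
- Oth at 15 d, in percent of the Sub charged

- the reaction counts as stopped when no species that holds the Sub changes by six tenths of a point or more over the second half of the time

I treat the fall of Sub as first-order decay. Its rate constant k is the logarithm of charge over Sub left, divided by time, and I read it at the first sampling time, 1.04 d: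

k (ash) = 2.58 d⁻¹, k (alder) = 2.71 d⁻¹

The charges were 0.052 M and 0.12 M, yet these readings lie close together, so I carry the ash value to this flask at 0.078 M:

half-life h = ln(2)/k = 0.268 d

n = time/h = 55.9

This number of halvings, n, says that if the fall stays first order, Sub in this flask reaches the scatter of a reading, 0.5 percentage points, well before 15 d, as the ash run did with 0.5% at 3.00 d.

But n tells how fast Sub falls, not where it goes. For that I take the Oth readings at 15.0 d, 95.4% and 95.1%, whose mean is 95.2%.

The forecast says all of Sub has reacted, with 100% used and Oth at 95.6%, a little above my mean. Its ground is that “The reaction stops because Sub is exhausted”.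

The flask gives all of Sub has reacted, with 100% used and Oth at 95.6%, as n of 55.9 led me to expect for Sub.

    Oth3 → Oth5 (k = 0.0250 h⁻¹)
    Oth4 → Ofp (k = 0.140 h⁻¹)
    Oth2 → Oth3 (k = 0.0500 h⁻¹)
    Oth3 ⇌ Oth4 (K = 1.10, k = 0.0880 h⁻¹)
    Sub ⇌ Oth2 (K = 0.470, k = 0.0350 h⁻¹)
    Sub → Oth (k = 0.110 h⁻¹)
    Oth4 → Oth (k = 0.580 h⁻¹)

At 0.247 d in this flask, Sub is used by the step to Oth 3.1 times as fast as by the forward step to Oth2 alone. In this flask the half-life of Sub by that forward rate alone, 0.83 d at the same moment, is short against 15 d.

With 0.13 M of Sub, a little above the alder charge, I keep n at 55.9 and expect Sub to fall to the scatter of a reading again. That neighbour flask computes to 0% of Sub left and Oth at 95.6%.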